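The target is a 20-membered oxa-bridged cyclophane: an unfunctionalised (CH2)14 chain joins C6 of ring B (the 1-aryloxy-2,4-dihydroxyphenyl ring) to C5 of ring A (the 3-hydroxy-5-alkylphenoxy ring). Since the chain carries no functionality, its C9–C10 bond (numbered from ring B) is chosen for ring closure. Ring-closing metathesis of a diaryl ether bearing a dec-9-enyl arm on ring B and a hex-5-enyl arm on ring A, with hydrogenation in the same flask, should give the saturated macrocycle in one operation. Both arms come from commercial ω-bromoalkenes. The precursor is assembled from 5-bromovanillin, whose OH, OMe, Br and CHO map onto the four substituents of ring B.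

Key step: step 5

Assumption (chemistry): the target has no stereocentre, and the E/Z geometry of the metathesis alkene is irrelevant because it is hydrogenated in the same step. Ring A is numbered C1 (ether O), C3 (OH), C5 (chain); ring B is numbered C1 (ether O), C2 and C4 (OH), C6 (chain); the bridge is numbered C1–C14 from ring B. Compounds 1, 2, 6 and 9 are taken as commercial.

Step 1
Reactants: 1 5-bromovanillin (3-bromo-4-hydroxy-5-methoxybenzaldehyde); 2 (3-chloro-5-methoxyphenyl)boronic acid
Product: 3 3-bromo-4-(3-chloro-5-methoxyphenoxy)-5-methoxybenzaldehyde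
Conditions: 2 (2.5 equiv), Cu(OAc)2 (1.0 equiv), pyridine (5 equiv), 4 Å molecular sieves, CH2Cl2, O2 (balloon), rt
Reagents that add atoms: none
Why: Chan–Lam coupling: the copper phenoxide of 1 transmetalates with 2 and reductive elimination forms the diaryl C–O bond under conditions that leave the aldehyde and both aryl halides untouched, and 2,6-disubstituted halophenols are established substrates for this O-arylation.

Step 2
Reactants: 3 3-bromo-4-(3-chloro-5-methoxyphenoxy)-5-methoxybenzaldehyde
Product: 5 3-bromo-4-(3-chloro-5-methoxyphenoxy)-5-methoxyphenol, via aryl formate 4 (not isolated)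
Conditions: mCPBA (1.5 equiv), CH2Cl2, 0 °C to rt; aq. Na2S2O3/NaHCO3 wash; then MeOH, HCl (cat.), rt
Reagents that add atoms: mCPBA (3-chloroperoxybenzoic acid), O=C(OO)c1cccc(Cl)c1
Why: Baeyer–Villiger (Dakin-type) oxidation: in the Criegee adduct the aryl group, activated by the para aryloxy oxygen, migrates in preference to hydride to give formate 4, which acid-catalysed methanolysis converts into the phenol, and since no alkene is present yet the peracid has no competing site.

Step 3
Reactants: 5 3-bromo-4-(3-chloro-5-methoxyphenoxy)-5-methoxyphenol; 6 10-bromodec-1-ene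
Product: 8 4-(3-chloro-5-methoxyphenoxy)-3-(dec-9-en-1-yl)-5-methoxyphenol, via dec-9-enylzinc bromide 7 (not isolated)
Conditions: 6 (2.4 equiv), Zn dust, LiCl, THF, 50 °C; then 5, PdCl2(dppf) (5 mol %), THF, 60 °C
Reagents that add atoms: none
Why: Negishi coupling: zerovalent palladium inserts into the C–Br bond in preference to the C–Cl bond, the primary alkylzinc transmetalates and the wide-bite-angle dppf ligand favours reductive elimination over β-hydride elimination so that the terminal alkene stays in place, while one equivalent of 7 is consumed by the phenolic O–H as a zinc phenoxide that does not interfere.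

Step 4
Reactants: 8 4-(3-chloro-5-methoxyphenoxy)-3-(dec-9-en-1-yl)-5-methoxyphenol; 9 6-bromohex-1-ene
Product: 11 3-(dec-9-en-1-yl)-4-[3-(hex-5-en-1-yl)-5-methoxyphenoxy]-5-methoxyphenol, via hex-5-enylzinc bromide 10 (not isolated)
Conditions: 9 (2.4 equiv), Zn dust, LiCl, THF, 50 °C; then 8, Pd(OAc)2 (3 mol %), SPhos (6 mol %), THF, 65 °C
Reagents that add atoms: none
Why: Negishi coupling of an aryl chloride: the electron-rich dialkylbiarylphosphine SPhos enables oxidative addition of zerovalent palladium to the remaining C–Cl bond and fast reductive elimination of the aryl–alkyl bond, and this catalyst type tolerates acidic O–H groups when an extra equivalent of organozinc is supplied.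

Step 5
Reactants: 11 3-(dec-9-en-1-yl)-4-[3-(hex-5-en-1-yl)-5-methoxyphenoxy]-5-methoxyphenol
Product: 13 saturated di-O-methyl macrocycle, via macrocyclic alkene 12 (not isolated)
Conditions: second-generation Grubbs catalyst RuCl2(=CHPh)(H2IMes)(PCy3) (10 mol %), ClCH2CH2Cl (1 mM), 60 °C, Ar sparge; then H2 (10 bar), 70 °C
Reagents that add atoms: none
Why: Ring-closing olefin metathesis: the ruthenium benzylidene exchanges onto one terminal alkene, the resulting alkylidene undergoes [2+2] cycloaddition with the second terminal alkene and the ruthenacyclobutane cycloreverts, joining bridge carbons C9 and C10 as a C=C bond and releasing ethene, whose loss drives the reaction. The closest known reaction type is the macrocyclic ring-closing metathesis of α,ω-dienes to cyclophanes followed by hydrogenation with the same ruthenium catalyst, which under H2 is converted into a ruthenium hydride that saturates the new alkene (tandem metathesis–hydrogenation). The 20-membered ring (ring A C5, C6 and C1, the ether oxygen, ring B C1 and C6, and the fourteen bridge carbons) is closed in an end-to-end macrocyclisation through a ruthenacyclobutane, each arm losing its terminal CH2. No stereocentre is formed, and the E/Z geometry of 12 is erased by the hydrogenation. The step needs intramolecular over intermolecular metathesis, which high dilution and the bent diaryl ether that holds the ortho and meta arms on the same side should secure, and it needs the alkenes to stay terminal, which the mild couplings of steps 3 and 4 and the fast initiation at unhindered monosubstituted alkenes should secure. The free phenol, the aryl methyl ethers and the diaryl ether neither bind nor quench the ruthenium carbene.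

Step 6
Reactants: 13 saturated di-O-methyl macrocycle
Product: 14 CNP0173380.0 (target)
Conditions: BBr3 (6 equiv), CH2Cl2, −78 °C to rt; then H2O
Reagents that add atoms: none
Why: Lewis-acid ether cleavage with BBr3: boron binds each methoxy oxygen and bromide removes the methyl group by SN2 attack, whereas the diaryl ether has no sp3 carbon for bromide to attack and the saturated bridge is inert, so hydrolysis of the aryl borates releases the three phenols.

Compound list
1 | 5-bromovanillin (3-bromo-4-hydroxy-5-methoxybenzaldehyde) | COc1cc(C=O)cc(Br)c1O | starting material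
2 | (3-chloro-5-methoxyphenyl)boronic acid | COc1cc(Cl)cc(B(O)O)c1 | starting material
3 | 3-bromo-4-(3-chloro-5-methoxyphenoxy)-5-methoxybenzaldehyde | COc1cc(C=O)cc(Br)c1Oc1cc(Cl)cc(OC)c1 | intermediate
4 | 3-bromo-4-(3-chloro-5-methoxyphenoxy)-5-methoxyphenyl formate (aryl formate) | COc1cc(OC=O)cc(Br)c1Oc1cc(Cl)cc(OC)c1 | intermediate
5 | 3-bromo-4-(3-chloro-5-methoxyphenoxy)-5-methoxyphenol | COc1cc(O)cc(Br)c1Oc1cc(Cl)cc(OC)c1 | intermediate
6 | 10-bromodec-1-ene | C=CCCCCCCCCBr | starting material
7 | dec-9-en-1-ylzinc bromide | C=CCCCCCCCC[Zn]Br | intermediate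
8 | 4-(3-chloro-5-methoxyphenoxy)-3-(dec-9-en-1-yl)-5-methoxyphenol | COc1cc(O)cc(CCCCCCCCC=C)c1Oc1cc(Cl)cc(OC)c1 | intermediate
9 | 6-bromohex-1-ene | C=CCCCCBr | starting material
10 | hex-5-en-1-ylzinc bromide | C=CCCCC[Zn]Br | intermediate
11 | 3-(dec-9-en-1-yl)-4-[3-(hex-5-en-1-yl)-5-methoxyphenoxy]-5-methoxyphenol | COc1cc(O)cc(CCCCCCCCC=C)c1Oc1cc(CCCCC=C)cc(OC)c1 | intermediate
12 | macrocyclic alkene: 20-membered diaryl ether ring with a C9=C10 double bond in the bridge (E/Z mixture), OMe at ring A C3 and ring B C2, OH at ring B C4 | COc1cc2cc(c1)Oc1c(OC)cc(O)cc1CCCCCCCCC=CCCCC2 | intermediate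
13 | saturated di-O-methyl macrocycle: the target with the ring A C3 and ring B C2 oxygens as methyl ethers | COc1cc2cc(c1)Oc1c(OC)cc(O)cc1CCCCCCCCCCCCCC2 | intermediate
14 | CNP0173380.0 | Oc1cc2cc(c1)Oc1c(O)cc(O)cc1CCCCCCCCCCCCCC2 | target

Total step count: 6. Longest linear sequence: 6 steps (1 → 3 → 5 → 8 → 11 → 13 → 14).

Steps most likely to fail

Step 1. The phenol of 1 is flanked by Br and OMe and deactivated by the para aldehyde, so transmetalation and C–O reductive elimination at copper may be slow. Protodeboronation and oxidative homocoupling of 2 could then consume the boronic acid first. Fallback: metal-free arylation with a diaryliodonium salt, setting out from 1 and coming back to the route at 3. Commercial 1-chloro-3-iodo-5-methoxybenzene would be oxidised to the trivalent iodine stage with mCPBA and TsOH·H2O in MeCN. Trapping with 1,3,5-trimethoxybenzene should give (3-chloro-5-methoxyphenyl)(2,4,6-trimethoxyphenyl)iodonium tosylate F1. The potassium phenoxide of 1 (K2CO3, MeCN, 50 °C) would then add to iodine, and ligand coupling should transfer the less electron-rich 3-chloro-5-methoxyphenyl group to oxygen, giving 3.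

Step 5. Intermolecular metathesis may compete with ring closure and give oligomers. Ruthenium hydrides formed by catalyst decay may move the terminal alkenes along the chain before closure, leading to ring-contracted homologues. Hydrogenation by the dilute ruthenium hydride may also stall. Fallback: closure of the same C9–C10 bond by reductive carbonyl coupling, setting out from 11 and coming back to the route at 14. Diene 11 would be O-methylated (MeI, K2CO3, acetone) to 1-(dec-9-en-1-yl)-2-[3-(hex-5-en-1-yl)-5-methoxyphenoxy]-3,5-dimethoxybenzene F2. Lemieux–Johnson cleavage of both terminal alkenes (OsO4 cat., NaIO4, 2,6-lutidine, dioxane–H2O) should give 9-{3,5-dimethoxy-2-[3-methoxy-5-(5-oxopentyl)phenoxy]phenyl}nonanal F3. Intramolecular McMurry coupling (TiCl3(DME)1.5, Zn–Cu couple, DME, reflux, slow addition) should join the two aldehyde carbons to the tri-O-methyl macrocyclic alkene F4. Hydrogenation (H2, Pd/C, EtOAc) would give the saturated tri-O-methyl macrocycle F5, and BBr3 in CH2Cl2 would cleave all three methyl ethers to 14.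

Step 4. Oxidative addition to the electron-neutral aryl chloride may be sluggish. The alkylpalladium intermediate may undergo β-hydride elimination and reinsertion, which would isomerise the hexenyl arm, and part of the organozinc is lost to the phenolic proton. Fallback: B-alkyl Suzuki–Miyaura coupling, setting out from 8 and coming back to the route at 11. Hexa-1,5-diene (excess) would be monohydroborated with 9-borabicyclo[3.3.1]nonane in THF, and the excess diene removed, to give 9-(hex-5-en-1-yl)-9-borabicyclo[3.3.1]nonane F6. Coupling with 8 (Pd(OAc)2, SPhos, K3PO4, THF–H2O, 65 °C) should proceed through the borate and tolerates the phenoxide, giving 11.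

Further compounds
F1 | step 1 | (3-chloro-5-methoxyphenyl)(2,4,6-trimethoxyphenyl)iodonium tosylate | COc1cc(Cl)cc([I+]c2c(OC)cc(OC)cc2OC)c1.Cc1ccc(S(=O)(=O)[O-])cc1
F2 | step 5 | 1-(dec-9-en-1-yl)-2-[3-(hex-5-en-1-yl)-5-methoxyphenoxy]-3,5-dimethoxybenzene | COc1cc(OC)cc(CCCCCCCCC=C)c1Oc1cc(CCCCC=C)cc(OC)c1
F3 | step 5 | 9-{3,5-dimethoxy-2-[3-methoxy-5-(5-oxopentyl)phenoxy]phenyl}nonanal | COc1cc(OC)cc(CCCCCCCCC=O)c1Oc1cc(CCCCC=O)cc(OC)c1
F4 | step 5 | tri-O-methyl macrocyclic alkene (C9=C10, E/Z mixture) | COc1cc2cc(c1)Oc1c(OC)cc(OC)cc1CCCCCCCCC=CCCCC2
F5 | step 5 | saturated tri-O-methyl macrocycle | COc1cc2cc(c1)Oc1c(OC)cc(OC)cc1CCCCCCCCCCCCCC2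
F6 | step 4 | 9-(hex-5-en-1-yl)-9-borabicyclo[3.3.1]nonane | C=CCCCCB1C2CCCC1CCC2
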